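**Assumption:** gibberellane numbering is used for all intermediates (C4 carries the C18 methyl and C19 carboxyl, C10 the C20 carboxyl, C6 the C7 carboxyl); β is the face of H-5 and H-9, α the face of the C19 and C20 carboxyls; the sense of induction of (R)-BINAP in step 5 is assumed, and (S)-BINAP is used if it proves opposite; the route is a proposal and has not been run.

## Retrosynthetic overview

1. Target triacid ⇐ its trimethyl ester ⇐ ring D by intramolecular alkenylchromium addition to a C13 ketone; the 2-bromoallyl group on C8 comes from a Sakurai addition to a ring C enone.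
2. Ring C enone ⇐ Birch reduction of an anisole ring, which also saturates C5=C6 and sets the trans A/B junction.
3. Key step: rings B and A are closed in one pot on a "C5 linchpin" vinyl sulfide by enantioselective Pd α-arylation (C10–C9), then 6-exo addition–elimination (C4–C5), then C4 methylation.
4. Linchpin ⇐ di-tert-butyl pimelate (C20, C10, C1–C4, C19) + the ketene dithioacetal of tert-butyl (2-bromo-5-methoxyphenyl)acetate (C5–C9, C11–C14, C7).
5. Ring order: C (aromatic, purchased) → B and A (one operation) → C dearomatized → D.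

## Route

Step 1
Reactants: 1 2-(2-bromo-5-methoxyphenyl)acetic acid
Product: 2 tert-butyl 2-(2-bromo-5-methoxyphenyl)acetate
Conditions: tert-butyl 2,2,2-trichloroacetimidate, BF3·OEt2 (cat.), CH2Cl2/cyclohexane, rt
Reagents that add atoms: tert-butyl 2,2,2-trichloroacetimidate, CC(C)(C)OC(=N)C(Cl)(Cl)Cl
Why: acid-catalysed O-alkylation of the acid by the imidate (tert-butyl esterification) gives an ester that resists enolate chemistry at its carbonyl and is later removed with acid; no stereocentre is formed.

Step 2
Reactants: 2 tert-butyl 2-(2-bromo-5-methoxyphenyl)acetate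
Product: 3 tert-butyl 2-(2-bromo-5-methoxyphenyl)-3,3-bis(methylsulfanyl)prop-2-enoate
Conditions: NaH (2.2 equiv), CS2, THF/DMF, 0 °C → rt; then MeI (2.4 equiv)
Reagents that add atoms: carbon disulfide, S=C=S; iodomethane, CI
Why: ketene dithioacetal synthesis (double deprotonation, CS2 capture, double S-methylation) turns the benzylic CH2 into a push–pull alkene whose β-carbon is the future C5 and removes the acidic benzylic hydrogens.

Step 3
Reactants: 4 heptanedioic acid (pimelic acid)
Product: 5 di-tert-butyl heptanedioate
Conditions: tert-butyl 2,2,2-trichloroacetimidate (2.5 equiv), BF3·OEt2 (cat.), CH2Cl2/cyclohexane, rt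
Reagents that add atoms: tert-butyl 2,2,2-trichloroacetimidate, CC(C)(C)OC(=N)C(Cl)(Cl)Cl
Why: the same imidate esterification gives a diester whose lithium enolate is slow to undergo Dieckmann closure, so it can be used as an open-chain nucleophile.

Step 4
Reactants: 3 tert-butyl 2-(2-bromo-5-methoxyphenyl)-3,3-bis(methylsulfanyl)prop-2-enoate; 5 di-tert-butyl heptanedioate
Product: 6 tri-tert-butyl 1-(2-bromo-5-methoxyphenyl)-2-(methylsulfanyl)hept-1-ene-1,3,7-tricarboxylate
Conditions: 5 (2.4 equiv), LiN(iPr)2 (2.2 equiv), THF, −78 °C; then 3, −78 → 0 °C; aq NH4Cl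
Reagents that add atoms: none
Why: vinylic substitution by conjugate addition–elimination of the pimelate lithium enolate at the bis(methylsulfanyl) carbon expels one thiolate and forms C5–C10; the product's C10–H is acidic and is deprotonated by the second enolate equivalent, which blocks a second substitution (alkene geometry and the C10 centre are labile and left undefined).

Step 5
Reactants: 6 tri-tert-butyl 1-(2-bromo-5-methoxyphenyl)-2-(methylsulfanyl)hept-1-ene-1,3,7-tricarboxylate
Product: 9 tri-tert-butyl (1R,4aR)-7-methoxy-1-methyl-2,3,4,4a-tetrahydro-1H-fluorene-1,4a,9-tricarboxylate, via methylthioindene triester 7 (not isolated), via C4-unmethylated fluorene triester 8 (not isolated)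
Conditions: Pd2(dba)3 (2.5 mol %), (R)-BINAP (6 mol %), NaOtBu (1.2 equiv), PhMe, 70 °C; then NaN(SiMe3)2 (2.3 equiv), THF, 0 °C → rt; then MeI (3 equiv), −78 → 0 °C
Reagents that add atoms: iodomethane, CI
Why: Proposed new method: a one-pot domino in which the delocalized C10 carbanion of 6 is arylated by the ortho C–Br bond (oxidative addition of zerovalent palladium, then C–C reductive elimination under control of the chiral ligand) to close ring B and set the C10 quaternary centre; only then is C5 electrophilic again, so the pendant ester enolate closes ring A by 6-exo addition–elimination of the second thiolate, and the resulting glutaconate-type anion is methylated at C4 (the terminus remote from the aryl ring) on the face anti to the pseudo-axial C10 ester, which places the C19 and C20 esters cis; the closest known reaction types are asymmetric Pd-catalysed intramolecular α-arylation giving benzylic quaternary centres (oxindole and indane syntheses), enolate substitution of β-(methylthio)acrylates, and C4 ester-enolate methylation anti to an axial C10 group in podocarpic-acid-type ring A syntheses.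

Step 6
Reactants: 9 tri-tert-butyl (1R,4aR)-7-methoxy-1-methyl-2,3,4,4a-tetrahydro-1H-fluorene-1,4a,9-tricarboxylate
Product: 10 (1R,4aR)-7-methoxy-1-methyl-2,3,4,4a-tetrahydro-1H-fluorene-1,4a,9-tricarboxylic acid
Conditions: TFA/CH2Cl2 (1:1), 0 °C → rt
Reagents that add atoms: none
Why: acidolysis of the three tert-butyl esters through the tert-butyl cation leaves the tetrasubstituted enoate and both quaternary centres untouched and gives the carboxylic acids, which as carboxylate salts survive the dissolving-metal step that esters would not.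

Step 7
Reactants: 10 (1R,4aR)-7-methoxy-1-methyl-2,3,4,4a-tetrahydro-1H-fluorene-1,4a,9-tricarboxylic acid
Product: 12 1-methyl-7-oxo-2,3,4,4a,4b,5,6,7,9,9a-decahydro-1H-fluorene-1,4a,9-tricarboxylic acid (gibberellane numbering: 13-oxo-8(14)-ene; H-5β; H-9β; 6β-CO2H; 19- and 20-CO2H α), via dienol ether triacid 11 (not isolated)
Conditions: Li, NH3(l), t-BuOH, THF, −78 → −33 °C; NH4Cl; then 2 M HCl, THF, rt
Reagents that add atoms: water, O
Why: Birch reduction of the tricarboxylate first reduces the aryl-conjugated C5=C6 acrylate with axial protonation at C5 from the β face, anti to the two axial α-carboxylates (trans A/B junction), then converts the anisole ring into the 1-methoxy-1,4-diene 11; aqueous HCl hydrolyses the enol ether and moves the 8,9-alkene into conjugation, and because C9 and C6 are both γ to the new enone they equilibrate to the more stable 9β-H and 6β-carboxyl arrangement.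

Step 8
Reactants: 12 1-methyl-7-oxo-2,3,4,4a,4b,5,6,7,9,9a-decahydro-1H-fluorene-1,4a,9-tricarboxylic acid
Product: 13 trimethyl 1-methyl-7-oxo-2,3,4,4a,4b,5,6,7,9,9a-decahydro-1H-fluorene-1,4a,9-tricarboxylate (same configuration as 12)
Conditions: Me3SiCHN2, PhMe/MeOH, 0 °C → rt
Reagents that add atoms: trimethylsilyldiazomethane, C[Si](C)(C)C=[N+]=[N-]
Why: O-methylation of the three acids by the diazoalkane in methanol proceeds under neutral conditions that do not touch the enone or any stereocentre.

Step 9
Reactants: 13 trimethyl 1-methyl-7-oxo-2,3,4,4a,4b,5,6,7,9,9a-decahydro-1H-fluorene-1,4a,9-tricarboxylate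
Product: 14 trimethyl 8a-(2-bromoprop-2-en-1-yl)-1-methyl-7-oxododecahydro-1H-fluorene-1,4a,9-tricarboxylate (gibberellane numbering: bromoallyl on C8 β and cis to H-9)
Conditions: (2-bromoallyl)trimethylsilane, TiCl4, CH2Cl2, −78 °C
Reagents that add atoms: (2-bromoprop-2-en-1-yl)trimethylsilane, C=C(Br)C[Si](C)(C)C
Why: Hosomi–Sakurai conjugate allylation of the TiCl4-activated enone forms the C8 quaternary centre; carbon nucleophiles add to such ring-fusion enones on the face of the adjacent angular hydrogen (H-9), giving the cis-fused B/C hydrindanone with C15 β.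

Step 10
Reactants: 14 trimethyl 8a-(2-bromoprop-2-en-1-yl)-1-methyl-7-oxododecahydro-1H-fluorene-1,4a,9-tricarboxylate
Product: 15 trimethyl ent-13-hydroxygibberell-16-ene-7,19,20-trioate (trimethyl ester of the target)
Conditions: CrCl2 (6 equiv), NiCl2 (5 mol %), DMF, 25 → 50 °C
Reagents that add atoms: none
Why: intramolecular Nozaki–Hiyama–Kishi reaction, in which the alkenyl–CrCl2 species formed from the vinyl bromide adds to the C13 ketone and tolerates the esters; the two-carbon tether from C8 can reach only one face of C13, so the bridged ring D, the 13-hydroxyl and the 16-methylene arise with the required configuration.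

Step 11
Reactants: 15 trimethyl ent-13-hydroxygibberell-16-ene-7,19,20-trioate
Product: 16 ent-13-hydroxygibberell-16-ene-7,19,20-trioic acid (the target gibberellin)
Conditions: n-PrSLi, HMPA, 25 °C; then 1 M HCl
Reagents that add atoms: none
Why: SN2 demethylation of the three methyl esters by thiolate works on the hindered C19 and C20 esters without touching the tertiary allylic alcohol or the exocyclic alkene, and C6 already has its thermodynamic configuration.

## Compound list

1 | 2-(2-bromo-5-methoxyphenyl)acetic acid | COc1ccc(Br)c(CC(=O)O)c1 | starting material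
2 | tert-butyl 2-(2-bromo-5-methoxyphenyl)acetate | COc1ccc(Br)c(CC(=O)OC(C)(C)C)c1 | intermediate
3 | tert-butyl 2-(2-bromo-5-methoxyphenyl)-3,3-bis(methylsulfanyl)prop-2-enoate | COc1ccc(Br)c(c1)C(C(=O)OC(C)(C)C)=C(SC)SC | intermediate
4 | heptanedioic acid (pimelic acid) | OC(=O)CCCCCC(=O)O | starting material
5 | di-tert-butyl heptanedioate | CC(C)(C)OC(=O)CCCCCC(=O)OC(C)(C)C | intermediate
6 | tri-tert-butyl 1-(2-bromo-5-methoxyphenyl)-2-(methylsulfanyl)hept-1-ene-1,3,7-tricarboxylate (E/Z mixture, racemic at C3) | COc1ccc(Br)c(c1)C(C(=O)OC(C)(C)C)=C(SC)C(C(=O)OC(C)(C)C)CCCCC(=O)OC(C)(C)C | intermediate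
7 | di-tert-butyl (1S)-1-(5-tert-butoxy-5-oxopentyl)-5-methoxy-2-(methylsulfanyl)-1H-indene-1,3-dicarboxylate (methylthioindene triester) | c23cc(OC)ccc2[C@](C(=O)OC(C)(C)C)(CCCCC(=O)OC(C)(C)C)C(SC)=C3C(=O)OC(C)(C)C | intermediate
8 | tri-tert-butyl (4aR)-7-methoxy-2,3,4,4a-tetrahydro-1H-fluorene-1,4a,9-tricarboxylate (C4-unmethylated fluorene triester, C1 epimers) | c23cc(OC)ccc2[C@]1(C(=O)OC(C)(C)C)CCCC(C(=O)OC(C)(C)C)C1=C3C(=O)OC(C)(C)C | intermediate
9 | tri-tert-butyl (1R,4aR)-7-methoxy-1-methyl-2,3,4,4a-tetrahydro-1H-fluorene-1,4a,9-tricarboxylate | c23cc(OC)ccc2[C@]1(C(=O)OC(C)(C)C)CCC[C@@](C)(C(=O)OC(C)(C)C)C1=C3C(=O)OC(C)(C)C | intermediate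
10 | (1R,4aR)-7-methoxy-1-methyl-2,3,4,4a-tetrahydro-1H-fluorene-1,4a,9-tricarboxylic acid | c23cc(OC)ccc2[C@]1(C(=O)O)CCC[C@@](C)(C(=O)O)C1=C3C(=O)O | intermediate
11 | 7-methoxy-1-methyl-2,3,4,4a,5,8,9,9a-octahydro-1H-fluorene-1,4a,9-tricarboxylic acid (dienol ether triacid; trans A/B with H-5β; C6 epimers) | C23CC(OC)=CCC=2[C@]1(C(=O)O)CCC[C@@](C)(C(=O)O)[C@H]1C3C(=O)O | intermediate
12 | 1-methyl-7-oxo-2,3,4,4a,4b,5,6,7,9,9a-decahydro-1H-fluorene-1,4a,9-tricarboxylic acid (H-5β, H-9β, 6β-CO2H, 19- and 20-CO2H α) | C23=CC(=O)CC[C@H]2[C@]1(C(=O)O)CCC[C@@](C)(C(=O)O)[C@H]1[C@@H]3C(=O)O | intermediate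
13 | trimethyl 1-methyl-7-oxo-2,3,4,4a,4b,5,6,7,9,9a-decahydro-1H-fluorene-1,4a,9-tricarboxylate (configuration as 12) | C23=CC(=O)CC[C@H]2[C@]1(C(=O)OC)CCC[C@@](C)(C(=O)OC)[C@H]1[C@@H]3C(=O)OC | intermediate
14 | trimethyl 8a-(2-bromoprop-2-en-1-yl)-1-methyl-7-oxododecahydro-1H-fluorene-1,4a,9-tricarboxylate (bromoallyl on C8 β, cis to H-9) | C=C(Br)C[C@]23CC(=O)CC[C@H]2[C@]1(C(=O)OC)CCC[C@@](C)(C(=O)OC)[C@H]1[C@@H]3C(=O)OC | intermediate
15 | trimethyl ent-13-hydroxygibberell-16-ene-7,19,20-trioate (trimethyl ester of the target; 4α- and 10α-CO2Me, 6β-CO2Me, H-5β, H-9β) | C=C1C[C@]23C[C@@]1(O)CC[C@H]2[C@]1(C(=O)OC)CCC[C@@](C)(C(=O)OC)[C@H]1[C@@H]3C(=O)OC | intermediate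
16 | ent-13-hydroxygibberell-16-ene-7,19,20-trioic acid (the target gibberellin; 4α- and 10α-CO2H, 6β-CO2H, H-5β, H-9β) | C=C1C[C@]23C[C@@]1(O)CC[C@H]2[C@]1(C(=O)O)CCC[C@@](C)(C(=O)O)[C@H]1[C@@H]3C(=O)O | target

## Step count and risks

Total steps: 11. Longest linear sequence: 10 (steps 1, 2, 4, 5, 6, 7, 8, 9, 10, 11).

**Step 5** is the most likely to fail. The enantioselective arylation of a delocalized ester carbanion, the order of the two ring closures and the site and face of the methylation are all untested in this setting. The fallback sets out from 6 and closes ring B without a transition metal by an elimination–addition (aryne) pathway. Lithium 2,2,6,6-tetramethylpiperidide (3.5 equiv, THF, −78 → −20 °C) deprotonates C10–H, the chain ester CH2 and then the aryl C–H ortho to bromine. Loss of bromide gives an aryne that the C10 carbanion can only capture at C9, and the resulting aryl anion is protonated by the amine. The same 6-exo addition–elimination and iodomethane quench follow. This gives racemic material, that is 9 together with its enantiomer tri-tert-butyl (1S,4aS)-7-methoxy-1-methyl-2,3,4,4a-tetrahydro-1H-fluorene-1,4a,9-tricarboxylate F1. Preparative chiral supercritical-fluid chromatography separates them, and the (1R,4aR) enantiomer rejoins the route at 9.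

**Step 9** is the second risk. C8 is flanked by C6 and C9, and the 6β-ester lies on the face the nucleophile must use. The fallback sets out from 13 and delivers the same group intramolecularly. Indium-mediated Barbier 1,2-addition of 2,3-dibromopropene to the C13 carbonyl (In powder, THF/H2O, rt) gives the tertiary bis-allylic alcohol trimethyl 7-(2-bromoprop-2-en-1-yl)-7-hydroxy-1-methyl-2,3,4,4a,4b,5,6,7,9,9a-decahydro-1H-fluorene-1,4a,9-tricarboxylate F2. Anionic oxy-Cope rearrangement (KH, 18-crown-6, THF, 0 °C → rt) then moves the bromoallyl group suprafacially from C13 to C8 and regenerates the ketone on protonation. This rejoins the route at 14, provided the Barbier addition places the allyl group on the β face of C13.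

**Step 10** is the third risk, because alkenylchromium reagents add sluggishly to ketones and the closure makes a bridged ring. The fallback sets out from 13 and closes ring D by a ketyl radical instead. Conjugate propargylation with allenyltributylstannane and TiCl4 (CH2Cl2, −78 °C) gives trimethyl 1-methyl-7-oxo-8a-(prop-2-yn-1-yl)dodecahydro-1H-fluorene-1,4a,9-tricarboxylate F3. Treatment with SmI2, HMPA and t-BuOH in THF generates the C13 ketyl, which cyclizes 5-exo onto the alkyne; reduction and protonation of the vinyl radical give the exocyclic methylene and the tertiary alcohol. This rejoins the route at 15.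

Further compounds
F1 | step 5 | tri-tert-butyl (1S,4aS)-7-methoxy-1-methyl-2,3,4,4a-tetrahydro-1H-fluorene-1,4a,9-tricarboxylate | c23cc(OC)ccc2[C@@]1(C(=O)OC(C)(C)C)CCC[C@](C)(C(=O)OC(C)(C)C)C1=C3C(=O)OC(C)(C)C
F2 | step 9 | trimethyl 7-(2-bromoprop-2-en-1-yl)-7-hydroxy-1-methyl-2,3,4,4a,4b,5,6,7,9,9a-decahydro-1H-fluorene-1,4a,9-tricarboxylate (bromoallyl β at C13) | C23=C[C@](O)(CC(Br)=C)CC[C@H]2[C@]1(C(=O)OC)CCC[C@@](C)(C(=O)OC)[C@H]1[C@@H]3C(=O)OC
F3 | step 10 | trimethyl 1-methyl-7-oxo-8a-(prop-2-yn-1-yl)dodecahydro-1H-fluorene-1,4a,9-tricarboxylate (propargyl on C8 β) | C#CC[C@]23CC(=O)CC[C@H]2[C@]1(C(=O)OC)CCC[C@@](C)(C(=O)OC)[C@H]1[C@@H]3C(=O)OC
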